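**Retrosynthetic overview**

1. Target 17 is obtained by hydrogenolysis of its hexa-O-benzyl ether 16, which already carries the only stereocentre (C2).
2. Ring C of the flavanone is closed last, at C2–C3, from the open-chain biaryl ketone 14 by an oxidative C–H/C–H coupling. The enabling feature is that C2 is benzylic, bonded to O1 and para to the ring B oxygen, so in 14 it is the CH2 of a para-oxybenzyl aryl ether and uniquely hydride-labile; C3 is the enolisable methyl of the C4 acetyl group, ortho to O1 on ring A.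
3. The C6–C8'' biaryl bond of 14 comes from a Suzuki–Miyaura coupling of flavone 8-boronate 7 with iodoacetophenone 13.
4. 7 comes from apigenin (benzylation, C8 iodination, borylation); 13 comes from 2',4',6'-trihydroxyacetophenone (4-O-benzylation, ortho O-alkylation with the future ring B/C2 unit, OH-directed iodination, benzylation).
5. Ring order: the flavone rings are bought with apigenin, rings A and B of the flavanone unit are used as arenes, then the biaryl bond is made, and ring C of the flavanone is formed last.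

Key step: step 9

Assumption: the target defines only C2 (S); the hindered C6–C8'' biaryl axis carries no descriptor, so it is left uncontrolled (14 is racemic at the axis; 16 and 17 are the 2S compounds without an axial descriptor).

**Route**

Step 1
Reactants: 1 apigenin; 2 benzyl bromide
Product: 3 5,7-bis(benzyloxy)-2-[4-(benzyloxy)phenyl]-4H-chromen-4-one
Conditions: BnBr (4 equiv), K2CO3, DMF, 80 °C
Reagents that add atoms: benzyl bromide, BrCc1ccccc1
Why: Williamson ether synthesis, run under forcing conditions so that the hydrogen-bonded 5-OH is alkylated as well as the 7- and 4'-OH groups.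

Step 2
Reactants: 3 tri-O-benzylapigenin; 4 N-iodosuccinimide
Product: 5 5,7-bis(benzyloxy)-2-[4-(benzyloxy)phenyl]-8-iodo-4H-chromen-4-one
Conditions: NIS (1.1 equiv), CF3CO2H (0.3 equiv), CH2Cl2/MeCN, rt
Reagents that add atoms: N-iodosuccinimide, O=C1CCC(=O)N1I
Why: Electrophilic aromatic iodination of the most electron-rich ring, where fully O-alkylated 5,7-dioxygenated flavones react at C8 because C6 lies between two benzyloxy groups.

Step 3
Reactants: 5 8-iodoflavone; 6 pinacolborane
Product: 7 5,7-bis(benzyloxy)-2-[4-(benzyloxy)phenyl]-8-(4,4,5,5-tetramethyl-1,3,2-dioxaborolan-2-yl)-4H-chromen-4-one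
Conditions: PdCl2(MeCN)2 (3 mol %), SPhos (12 mol %), pinacolborane (3 equiv), Et3N (4 equiv), 1,4-dioxane, 90 °C
Reagents that add atoms: pinacolborane, B1OC(C)(C)C(C)(C)O1
Why: Palladium-catalysed Miyaura-type borylation of an aryl iodide with pinacolborane, in which the dialkylbiarylphosphine copes with the two ortho substituents and the chromone carbonyl is tolerated.

Step 4
Reactants: 8 2',4',6'-trihydroxyacetophenone; 2 benzyl bromide
Product: 9 1-[4-(benzyloxy)-2,6-dihydroxyphenyl]ethanone
Conditions: BnBr (1.0 equiv), K2CO3 (1.05 equiv), DMF, 0 °C to rt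
Reagents that add atoms: benzyl bromide, BrCc1ccccc1
Why: Williamson ether synthesis that should go first to the para OH, which is the most acidic and is not held in a hydrogen bond to the acetyl group.

Step 5
Reactants: 9 4-O-benzyl phloroacetophenone; 10 4-(benzyloxy)benzyl chloride
Product: 11 1-[4-(benzyloxy)-2-{[4-(benzyloxy)benzyl]oxy}-6-hydroxyphenyl]ethanone
Conditions: 10 (1.05 equiv), K2CO3 (1.2 equiv), KI (cat.), acetone, reflux
Reagents that add atoms: 4-(benzyloxy)benzyl chloride, ClCc1ccc(OCc2ccccc2)cc1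
Why: Williamson ether synthesis that stops after one of the two equivalent ortho OH groups, because the remaining one is chelated to the carbonyl; it installs the future C2 and ring B on the future O1.

Step 6
Reactants: 11 mono-phenol; 4 N-iodosuccinimide
Product: 12 1-[4-(benzyloxy)-6-{[4-(benzyloxy)benzyl]oxy}-2-hydroxy-3-iodophenyl]ethanone
Conditions: NIS (1.0 equiv), DMF, 0 °C to rt, dark
Reagents that add atoms: N-iodosuccinimide, O=C1CCC(=O)N1I
Why: Electrophilic aromatic iodination directed ortho to the free phenol, at the ring position that is also the less hindered one, which places the halogen next to the future 5-OH.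

Step 7
Reactants: 12 iodophenol; 2 benzyl bromide
Product: 13 1-[2,4-bis(benzyloxy)-6-{[4-(benzyloxy)benzyl]oxy}-3-iodophenyl]ethanone
Conditions: BnBr (1.5 equiv), K2CO3 (2 equiv), DMF, 60 °C
Reagents that add atoms: benzyl bromide, BrCc1ccccc1
Why: Williamson ether synthesis on the chelated, hindered phenol, which removes the only free OH before the coupling and the oxidation.

Step 8
Reactants: 7 flavone 8-boronate; 13 iodoacetophenone
Product: 14 8-[3-acetyl-2,6-bis(benzyloxy)-4-{[4-(benzyloxy)benzyl]oxy}phenyl]-5,7-bis(benzyloxy)-2-[4-(benzyloxy)phenyl]-4H-chromen-4-one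
Conditions: Pd(OAc)2 (5 mol %), SPhos (10 mol %), K3PO4 (3 equiv), toluene/H2O (10:1), 100 °C
Reagents that add atoms: none
Why: Suzuki–Miyaura coupling with a dialkylbiarylphosphine ligand, a system made for tetra-ortho-substituted biaryls; the ketone and all ethers are inert to the weak base.

Step 9
Reactants: 14 biaryl ketone
Product: 16 (2S)-5,7-bis(benzyloxy)-6-{5,7-bis(benzyloxy)-2-[4-(benzyloxy)phenyl]-4-oxo-4H-chromen-8-yl}-2-[4-(benzyloxy)phenyl]-2,3-dihydro-4H-chromen-4-one, via oxocarbenium ion 15 (not isolated)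
Conditions: DDQ (1.1 equiv), (R)-TRIP (3,3'-bis(2,4,6-triisopropylphenyl)-1,1'-binaphthyl-2,2'-diyl hydrogen phosphate, 10 mol %), 4 Å molecular sieves, CH2Cl2, −30 to 0 °C
Reagents that add atoms: none
Why: Proposed new method: DDQ removes hydride from the only para-alkoxybenzylic ether C–H of 14 (the future C2–H, activated by O1 and by the para oxygen of ring B), the chiral phosphoric acid protonates the DDQ hydroquinone anion so that DDQH2 precipitates and oxocarbenium ion 15 is left as a contact ion pair with the chiral phosphate, and the enol of the ortho acetyl group (formed under the same acid) attacks C2 through its CH2 carbon, which forms the C2–C3 bond and returns the proton to the catalyst. The closest known reaction types are the DDQ-mediated oxidative C–H cleavage of para-methoxybenzyl ethers with intramolecular enol acetate capture to 2-aryltetrahydropyran-4-ones and the chiral-phosphate-controlled cyclisations of oxocarbenium ions (oxa-Pictet–Spengler and Prins type); their combination on an O-aryl oxocarbenium ion with a ketone enol under catalyst control is new. Ring C closes in the 6-(enolendo)-endo-trig mode onto the O1=C2 bond of 15, and an O-attack product (a 4-methylene-1,3-benzodioxine) would re-ionise under the acid and converge on the same ketone by a Petasis–Ferrier-type 1,3 O-to-C shift. The C2 stereocentre is set by the catalyst alone: the phosphate stays paired with the planar cation and hydrogen-bonded to the enol OH, so that the enol carbon is delivered to one face of C2 (the antipode of the acid that gives 2S is to be fixed on a model ether; (R)-TRIP is written). The step needs site selectivity against five plain benzyl ethers, which the para oxygen of ring B secures because only this CH2 gives a quinoid-stabilised cation, and it needs the product to persist, which should hold because the C–C bond formation is irreversible and DDQ at this loading and temperature dehydrogenates flavanones only on heating.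

Step 10
Reactants: 16 hexa-O-benzyl flavanone–flavone
Product: 17 (2S)-5,7-dihydroxy-6-[5,7-dihydroxy-2-(4-hydroxyphenyl)-4-oxo-4H-chromen-8-yl]-2-(4-hydroxyphenyl)-2,3-dihydro-4H-chromen-4-one (CNP0154104.1)
Conditions: H2 (1 atm), 10% Pd/C, THF/MeOH (1:1), rt, stopped at full debenzylation
Reagents that add atoms: none
Why: Catalytic hydrogenolysis of six aryl benzyl ethers under neutral conditions, which avoids the base-induced ring opening that would racemise C2 and should leave the flavone double bond and the ring C benzylic C–O bond intact.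

**Compound list**

1 | apigenin | O=c1cc(-c2ccc(O)cc2)oc2cc(O)cc(O)c12 | starting material
2 | benzyl bromide | BrCc1ccccc1 | starting material
3 | 5,7-bis(benzyloxy)-2-[4-(benzyloxy)phenyl]-4H-chromen-4-one | O=c1cc(-c2ccc(OCc3ccccc3)cc2)oc2cc(OCc3ccccc3)cc(OCc3ccccc3)c12 | intermediate
4 | N-iodosuccinimide | O=C1CCC(=O)N1I | starting material
5 | 5,7-bis(benzyloxy)-2-[4-(benzyloxy)phenyl]-8-iodo-4H-chromen-4-one | O=c1cc(-c2ccc(OCc3ccccc3)cc2)oc2c(I)c(OCc3ccccc3)cc(OCc3ccccc3)c12 | intermediate
6 | pinacolborane | B1OC(C)(C)C(C)(C)O1 | starting material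
7 | 5,7-bis(benzyloxy)-2-[4-(benzyloxy)phenyl]-8-(4,4,5,5-tetramethyl-1,3,2-dioxaborolan-2-yl)-4H-chromen-4-one | O=c1cc(-c2ccc(OCc3ccccc3)cc2)oc2c(B3OC(C)(C)C(C)(C)O3)c(OCc3ccccc3)cc(OCc3ccccc3)c12 | intermediate
8 | 2',4',6'-trihydroxyacetophenone | CC(=O)c1c(O)cc(O)cc1O | starting material
9 | 1-[4-(benzyloxy)-2,6-dihydroxyphenyl]ethanone | CC(=O)c1c(O)cc(OCc2ccccc2)cc1O | intermediate
10 | 4-(benzyloxy)benzyl chloride | ClCc1ccc(OCc2ccccc2)cc1 | starting material
11 | 1-[4-(benzyloxy)-2-{[4-(benzyloxy)benzyl]oxy}-6-hydroxyphenyl]ethanone | CC(=O)c1c(O)cc(OCc2ccccc2)cc1OCc1ccc(OCc2ccccc2)cc1 | intermediate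
12 | 1-[4-(benzyloxy)-6-{[4-(benzyloxy)benzyl]oxy}-2-hydroxy-3-iodophenyl]ethanone | CC(=O)c1c(O)c(I)c(OCc2ccccc2)cc1OCc1ccc(OCc2ccccc2)cc1 | intermediate
13 | 1-[2,4-bis(benzyloxy)-6-{[4-(benzyloxy)benzyl]oxy}-3-iodophenyl]ethanone | CC(=O)c1c(OCc2ccccc2)c(I)c(OCc2ccccc2)cc1OCc1ccc(OCc2ccccc2)cc1 | intermediate
14 | 8-[3-acetyl-2,6-bis(benzyloxy)-4-{[4-(benzyloxy)benzyl]oxy}phenyl]-5,7-bis(benzyloxy)-2-[4-(benzyloxy)phenyl]-4H-chromen-4-one | CC(=O)c1c(OCc2ccccc2)c(-c2c(OCc3ccccc3)cc(OCc3ccccc3)c3c(=O)cc(-c4ccc(OCc5ccccc5)cc4)oc23)c(OCc2ccccc2)cc1OCc1ccc(OCc2ccccc2)cc1 | intermediate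
15 | O-aryl oxocarbenium ion derived from 14 by loss of hydride at the para-benzyloxybenzylic CH2 (cation shown; counter-ion is the chiral phosphate) | CC(=O)c1c(OCc2ccccc2)c(-c2c(OCc3ccccc3)cc(OCc3ccccc3)c3c(=O)cc(-c4ccc(OCc5ccccc5)cc4)oc23)c(OCc2ccccc2)cc1[O+]=Cc1ccc(OCc2ccccc2)cc1 | intermediate (not isolated)
16 | (2S)-5,7-bis(benzyloxy)-6-{5,7-bis(benzyloxy)-2-[4-(benzyloxy)phenyl]-4-oxo-4H-chromen-8-yl}-2-[4-(benzyloxy)phenyl]-2,3-dihydro-4H-chromen-4-one | O=C1C[C@@H](c2ccc(OCc3ccccc3)cc2)Oc2cc(OCc3ccccc3)c(-c3c(OCc4ccccc4)cc(OCc4ccccc4)c4c(=O)cc(-c5ccc(OCc6ccccc6)cc5)oc34)c(OCc3ccccc3)c21 | intermediate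
17 | (2S)-5,7-dihydroxy-6-[5,7-dihydroxy-2-(4-hydroxyphenyl)-4-oxo-4H-chromen-8-yl]-2-(4-hydroxyphenyl)-2,3-dihydro-4H-chromen-4-one | O=C1C[C@@H](c2ccc(O)cc2)Oc2cc(O)c(-c3c(O)cc(O)c4c(=O)cc(-c5ccc(O)cc5)oc34)c(O)c21 | target

**Step count and risks**

Total step count: 10. Longest linear sequence: 7 steps (steps 4, 5, 6, 7, 8, 9 and 10, from 8).

Steps most likely to fail:

Step 9. Facial control may be weak if a racemic closure through the achiral DDQ-hydroquinone anion pair outruns anion exchange with the chiral phosphate. The acid may also cleave the para-alkoxybenzyl ether by ionisation, and the two axial rotamers of 14 may respond differently to the catalyst. The fallback uses known chemistry, sets out from 14 and comes back at 16. DDQ in wet CH2Cl2 (pH 7 buffer) cleaves the para-benzyloxybenzyl ether oxidatively to the free phenol 8-[3-acetyl-2,6-bis(benzyloxy)-4-hydroxyphenyl]-5,7-bis(benzyloxy)-2-[4-(benzyloxy)phenyl]-4H-chromen-4-one F1. Heating F1 with N,N-dimethylformamide dimethyl acetal gives the enaminone 8-{2,6-bis(benzyloxy)-3-[(E)-3-(dimethylamino)acryloyl]-4-hydroxyphenyl}-5,7-bis(benzyloxy)-2-[4-(benzyloxy)phenyl]-4H-chromen-4-one F2. HCl in CH2Cl2 closes F2 to the chromone 5,7-bis(benzyloxy)-6-{5,7-bis(benzyloxy)-2-[4-(benzyloxy)phenyl]-4-oxo-4H-chromen-8-yl}-4H-chromen-4-one F3, so that ring C is here closed at O1–C2. An asymmetric conjugate addition of 4-(benzyloxy)phenylboronic acid to F3, catalysed by Pd(OCOCF3)2 with the tert-butyl pyridine-oxazoline ligand antipode that gives 2S (NH4PF6, H2O, ClCH2CH2Cl, 60 °C), then sets C2 and gives 16. The 2-aryl-substituted flavone unit should not compete as an acceptor.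

Step 8. Protodeboronation of the doubly ortho-oxygenated boronate 7 may outrun transmetalation to the hindered arylpalladium species, and oxidative addition into the very electron-rich iodide 13 may be slow. The fallback reverses the roles of the partners; it sets out from 13 and 5 and comes back at 14. Borylation of 13 (pinacolborane, PdCl2(MeCN)2, SPhos, Et3N, dioxane) gives 1-[2,4-bis(benzyloxy)-6-{[4-(benzyloxy)benzyl]oxy}-3-(4,4,5,5-tetramethyl-1,3,2-dioxaborolan-2-yl)phenyl]ethanone F4. F4 is then coupled with iodoflavone 5 (Pd(OAc)2, SPhos, K3PO4, toluene/H2O), so that oxidative addition takes place at the less electron-rich flavone ring.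

Step 4. Over-alkylation and poor discrimination among the three OH groups (with some C-benzylation) may erode the mono-ether. The fallback sets out from 8 and comes back at 9. Exhaustive benzylation of the two OH groups that are not chelated (BnBr 2.1 equiv, K2CO3, acetone, reflux) gives 1-[2,4-bis(benzyloxy)-6-hydroxyphenyl]ethanone F5. BCl3 (2.2 equiv, CH2Cl2, −78 to 0 °C) then removes only the benzyl group ortho to the carbonyl by chelation-controlled dealkylation and gives 9.

Further compounds

F1 | step 9 | 8-[3-acetyl-2,6-bis(benzyloxy)-4-hydroxyphenyl]-5,7-bis(benzyloxy)-2-[4-(benzyloxy)phenyl]-4H-chromen-4-one | CC(=O)c1c(OCc2ccccc2)c(-c2c(OCc3ccccc3)cc(OCc3ccccc3)c3c(=O)cc(-c4ccc(OCc5ccccc5)cc4)oc23)c(OCc2ccccc2)cc1O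
F2 | step 9 | 8-{2,6-bis(benzyloxy)-3-[(E)-3-(dimethylamino)acryloyl]-4-hydroxyphenyl}-5,7-bis(benzyloxy)-2-[4-(benzyloxy)phenyl]-4H-chromen-4-one | CN(C)/C=C/C(=O)c1c(OCc2ccccc2)c(-c2c(OCc3ccccc3)cc(OCc3ccccc3)c3c(=O)cc(-c4ccc(OCc5ccccc5)cc4)oc23)c(OCc2ccccc2)cc1O
F3 | step 9 | 5,7-bis(benzyloxy)-6-{5,7-bis(benzyloxy)-2-[4-(benzyloxy)phenyl]-4-oxo-4H-chromen-8-yl}-4H-chromen-4-one | O=c1ccoc2cc(OCc3ccccc3)c(-c3c(OCc4ccccc4)cc(OCc4ccccc4)c4c(=O)cc(-c5ccc(OCc6ccccc6)cc5)oc34)c(OCc3ccccc3)c12
F4 | step 8 | 1-[2,4-bis(benzyloxy)-6-{[4-(benzyloxy)benzyl]oxy}-3-(4,4,5,5-tetramethyl-1,3,2-dioxaborolan-2-yl)phenyl]ethanone | CC(=O)c1c(OCc2ccccc2)c(B2OC(C)(C)C(C)(C)O2)c(OCc2ccccc2)cc1OCc1ccc(OCc2ccccc2)cc1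
F5 | step 4 | 1-[2,4-bis(benzyloxy)-6-hydroxyphenyl]ethanone | CC(=O)c1c(O)cc(OCc2ccccc2)cc1OCc1ccccc1
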